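## Structural features

Myristinin D is a 2,4-diarylchroman (4-arylflavan). A resorcinol-type A ring (C4a–C8a, 7-OH) is fused to a dihydropyran ring (O1, C2, C3, C4). C2 carries a 4-hydroxyphenyl B ring. C4 carries carbon D3 of a 2,4,6-trihydroxyphenyl ketone (D ring, atoms D1–D6), whose carbonyl on D1 bears the 8-phenyloctyl chain (9-phenylnonanoyl).

The only stereocentres are C2 (S) and C4 (R). They are 1,3-related across the C3 methylene and trans, and C3 carries no group that could relay one to the other.

C4 is a crowded diarylmethine flanked by the D2 and D4 hydroxyls. The C4–D3 bond is acid-labile (retro-Friedel–Crafts on a very electron-rich ring). The C2–O1 bond is a para-hydroxybenzylic ether that can ionise under acid or open through a quinone methide under base, which would scramble C2. Five free phenols, a nucleophilic free position D5 and the aryl ketone limit the reagents that can be used late.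

The real difficulty is the absolute configuration at the hindered C4 together with the trans C2/C4 relationship.

The feature exploited: the phenol oxygen on D4 (equally that on D2) lies 1,3 across the pyran ring from C2 and reaches it when the D ring is pseudoaxial. It can therefore bridge C2 as a diaryl acetal O1–C2–O(D4), a dibenzo-fused 2,8-dioxabicyclo[3.3.1]nonane. This places a leaving group on exactly the face of C2 that the D ring covers, so a carbon nucleophile (the B ring) can enter only trans.

## Logic of the disconnections

**15 ⇒ 14.** Four O–CH2Ph bonds are cut. Five free phenols would not survive an organozinc reagent and a silyl triflate. Benzyl is chosen because it leaves under neutral conditions, whereas acid would threaten C4–D3 and C2–O1. Demand: the hydrogenolysis must spare the cyclic benzylic ether C2–O1 and the ketone.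

**14 ⇒ 10 + 11 (key).** The C2–C1(B ring) bond is cut and C2 is reconnected to the D4 oxygen. In one sentence: 14 arises when the aryl group of 12 (made from 11) opens the bridged acetal 10 at C2 with inversion. The cut removes the B ring and makes C2 a dependent centre; the precursor is a rigid bicycle with one freely chosen stereocentre (C4). Demand: the C2–O(D4) bond, not C2–O1, must ionise; the aryl group must come from outside, anti to the D ring; the ketone must be left alone. The silyl ether 13 is the primary product.

**10 ⇒ 9.** Two O–benzyl bonds on D2 and D6 are cut. Capping these oxygens prevents any metal phenoxide on the D ring from delivering the nucleophile to the wrong face. Demand: O- rather than C-alkylation of an acylphloroglucinol-type ring.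

**9 ⇒ 4 + 7.** The C4–D3 bond and both acetal bonds at C2 (O1–C2 and O(D4)–C2) are cut. This falls back to two achiral pieces of similar size; lactol 8 is the intermediate. Demand: catalytic control of the enantioface at C4. The bridge can close only cis, so C2 follows automatically.

**7 ⇒ 5 + 6.** The C=C bond of the enal (future C3–C4) is cut; a two-carbon homologation of a catalogue salicylaldehyde. Demand: E geometry and a single homologation.

**4 ⇒ 1 + 2.** The aryl–C(=O) bond is cut, through acid chloride 3. Demand: mono-C-acylation of the symmetric triol.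

## Other disconnections considered

**Alternative 1:** (the first that comes to mind) Cut C4–D3. Forward key step: acid-promoted Friedel–Crafts alkylation of 4 by the C4 benzylic cation generated from the (2S)-flavan-4-ol A1, then deprotection.
- A1 needs its own asymmetric synthesis of about five to six steps (chalcone, enantioselective carbonyl reduction, invertive ring closure, benzylic oxidation).
- The stereo-determining C4–D3 bond would be made under the same acid that can break it. 4 has two equivalent nucleophilic carbons, so double alkylation is possible. The trans preference rests only on 1,3-induction from an equatorial C2 aryl group.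
- The chosen plan sets C4 by catalyst control and C2 by an irreversible C–C bond formation, in six steps overall.

**Alternative 2:** Cut O1–C2 and C3–C4. Forward key step: chiral Brønsted-acid-catalysed [4+2] cycloaddition of the ortho-quinone methide generated from benzhydrol A2 with a para-oxygenated styrene. This closes the pyran ring and sets both centres at once.
- In the favoured endo transition state the "outside" aryl group on the methide carbon and the endo aryl group of the styrene end up on the same face. The expected product is therefore the 2,4-cis chroman A3, the wrong relative configuration for 15.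
- Reaching the trans series would need the exo mode or an inversion of one centre afterwards. The di-ortho-substituted aryl group on the methide carbon is also a poor fit for a tight chiral ion pair.

**Alternative 3:** Cut C4–D3 and the C2–H bond. Forward key step: chiral-anion-controlled [3+3] annulation of the flavylium salt A4 with 4 to the bridged ketal A5 (B ring already on C2), then reductive opening of C2–O(D4).
- This is the shortest plan on paper. However, the hydride would have to replace the bridging oxygen with retention, entering syn to the D ring, to give the trans flavan.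
- Attack anti to the pseudoaxial D ring is the sterically favoured path and leads to the cis series.
- The chosen plan keeps the same bicyclic topology but brings in the B ring, not hydrogen, as the incoming group. The favoured anti attack then gives trans.

Key step: step 5

Assumption: 1, 2, 5, 6 and 11 (as a THF solution) are taken as catalogue compounds, and the dextrorotatory natural product is taken to be the (2S,4R) isomer written in the target SMILES.

## Route

Step 1
Reactants: 1 9-phenylnonanoic acid; 2 phloroglucinol
Product: 4 9-phenyl-1-(2,4,6-trihydroxyphenyl)nonan-1-one, via 9-phenylnonanoyl chloride 3 (not isolated)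
Conditions: (COCl)2, DMF (cat.), CH2Cl2, 0 °C → rt, evaporate; then 2, AlCl3, PhNO2–CH2Cl2, 0 → 40 °C; aq. HCl
Reagents that add atoms: none
Why: Friedel–Crafts acylation; acid chloride 3 acylates the AlCl3-complexed triol at carbon, the first acyl group deactivates the ring (chelated vinylogous acid) so monoacylation is expected, and the remote phenyl ring is far less nucleophilic than 2.

Step 2
Reactants: 5 4-(benzyloxy)-2-hydroxybenzaldehyde; 6 (triphenylphosphoranylidene)acetaldehyde
Product: 7 (E)-3-[4-(benzyloxy)-2-hydroxyphenyl]prop-2-enal
Conditions: PhMe, 90 °C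
Reagents that add atoms: none
Why: Wittig olefination with a stabilised formylmethylene ylide should give the E-enal; the weakly basic ylide tolerates the free ortho-phenol, and the donor-substituted product enal is less electrophilic than 5, which limits a second homologation.

Step 3
Reactants: 4 9-phenyl-1-(2,4,6-trihydroxyphenyl)nonan-1-one; 7 (E)-3-[4-(benzyloxy)-2-hydroxyphenyl]prop-2-enal
Product: 9 bridged acetal (dibenzo-fused 2,8-dioxabicyclo[3.3.1]nonane; flavan numbering (2S,4R); C4 bonded to D3, acetal carbon C2 bonded to O1 and to the D4 oxygen; 7-OBn; free OH on D2 and D6; 9-phenylnonanoyl on D1), via chroman-2-ol lactol 8 (not isolated)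
Conditions: (R)-α,α-diphenylprolinol trimethylsilyl ether (20 mol %), PhCO2H (20 mol %), CH2Cl2, 0 °C → rt; then p-TsOH·H2O (10 mol %), 4 Å MS, rt
Reagents that add atoms: none
Why: Iminium-ion-catalysed enantioselective Friedel–Crafts-type conjugate addition, then hemiacetalisation and acid-catalysed acetalisation; in the E,s-trans iminium ion of 7 the (R)-catalyst shields the Si face of Cβ (aryl > Cα > H), so the phenolate carbon D3 of 4 (D3 and D5 are equivalent) adds to the Re face and sets C4 as R, and the aldehyde is trapped by the A-ring phenol (lactol 8) and then by the D4 phenol. The bridge can span only one face of the pyran ring, so the acetal carbon C2 is slaved to C4 (2S), and the acetal removes the aldehyde from retro-Michael pathways.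

Step 4
Reactants: 9 bridged acetal diol
Product: 10 bis(O-benzyl) ether of 9 (OBn on D2 and D6; flavan numbering (2S,4R))
Conditions: BnBr, K2CO3, Bu4NI (cat.), DMF, 60 °C
Reagents that add atoms: benzyl bromide (BrCc1ccccc1)
Why: Williamson O-alkylation of the two remaining D-ring phenoxides (the chelated one needs DMF and warming); the diaryl acetal, the ketone and C4 are inert to carbonate, and capping both oxygens ensures that no metal phenoxide sits on the D ring in step 5.

Step 5
Reactants: 10 bis(O-benzyl) bridged acetal; 11 [4-(benzyloxy)phenyl]magnesium bromide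
Product: 14 1-{2,6-bis(benzyloxy)-3-[(2S,4R)-7-(benzyloxy)-2-[4-(benzyloxy)phenyl]chroman-4-yl]-4-hydroxyphenyl}-9-phenylnonan-1-one, via [4-(benzyloxy)phenyl]zinc chloride 12 (not isolated), via aryl trimethylsilyl ether 13 (not isolated)
Conditions: 11, ZnCl2, THF, 0 °C (gives 12); 10, TMSOTf, CH2Cl2, −78 °C, then 12, −78 → −30 °C; aq. NH4Cl, then citric acid, THF–H2O, 0 °C
Reagents that add atoms: none
Why: Mechanism: TMSOTf silylates the acetal oxygen on D4 and the C2–O(D4) bond ionises to a 2-chromanyl oxocarbenium ion (O1=C2); this oxygen is the better leaving group (para to the ketone, a vinylogous carboxylate) and O1 on the electron-richer A ring is the better donor, so both effects select the cleavage that keeps the A-ring pyran. The closest known reaction type is the Lewis-acid-mediated C-arylation of cyclic acetals and lactol derivatives by arylzinc reagents through oxocarbenium ions, as in C-aryl glycoside synthesis. No ring is closed: the dioxocine bridge is opened and the pyran ring is kept. The one new stereocentre, C2, is under substrate control: the silylated D ring on C4 is pseudoaxial (peri strain with H5 otherwise) and covers the face from which its oxygen left, so the aryl group of 12 should enter anti to the D ring with inversion at C2 to give (2S,4R). The step needs three selectivities: ionisation of C2–O(D4) and not C2–O1 (secured as above); external anti delivery (secured because every D-ring oxygen is capped by benzyl or silyl, so no zinc phenoxide can hand the aryl group to the syn face); and attack on the cation in preference to the ketone (secured by the low carbonyl reactivity of an arylzinc halide toward a di-ortho-substituted aryl ketone). The new C–C bond is not reversible under the conditions, and the cold quench limits acid-mediated ionisation of C2–O1 in the product. Mild acidic work-up cleaves the aryl silyl ether 13 to the phenol 14.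

Step 6
Reactants: 14 tetrabenzyl monophenol
Product: 15 (+)-myristinin D, 1-{2,4,6-trihydroxy-3-[(2S,4R)-7-hydroxy-2-(4-hydroxyphenyl)chroman-4-yl]phenyl}-9-phenylnonan-1-one
Conditions: H2 (1 atm), Pd(OH)2/C, EtOAc–MeOH, rt
Reagents that add atoms: none
Why: Hydrogenolysis of four aryl benzyl ethers; under neutral conditions at 1 atm the cyclic benzylic ether C2–O1 and the chelated, electron-rich aryl ketone are expected to persist, and neither stereocentre is involved.

## Compound list

1 | 9-phenylnonanoic acid | OC(=O)CCCCCCCCc1ccccc1 | starting material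
2 | phloroglucinol (benzene-1,3,5-triol) | Oc1cc(O)cc(O)c1 | starting material
3 | 9-phenylnonanoyl chloride | ClC(=O)CCCCCCCCc1ccccc1 | intermediate
4 | 9-phenyl-1-(2,4,6-trihydroxyphenyl)nonan-1-one | O=C(CCCCCCCCc1ccccc1)c1c(O)cc(O)cc1O | intermediate
5 | 4-(benzyloxy)-2-hydroxybenzaldehyde | O=Cc1ccc(OCc2ccccc2)cc1O | starting material
6 | (triphenylphosphoranylidene)acetaldehyde | O=CC=P(c1ccccc1)(c1ccccc1)c1ccccc1 | starting material
7 | (E)-3-[4-(benzyloxy)-2-hydroxyphenyl]prop-2-enal | O=C/C=C/c1ccc(OCc2ccccc2)cc1O | intermediate
8 | 1-{3-[(4R)-7-(benzyloxy)-2-hydroxychroman-4-yl]-2,4,6-trihydroxyphenyl}-9-phenylnonan-1-one (lactol, both C2 epimers) | O=C(CCCCCCCCc1ccccc1)c1c(O)cc(O)c([C@@H]2CC(O)Oc3cc(OCc4ccccc4)ccc32)c1O | intermediate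
9 | bridged acetal, flavan numbering (2S,4R): C4–D3 bond, C2 bonded to O1 and O(D4), 7-OBn, OH on D2 and D6, 9-phenylnonanoyl on D1 | O=C(CCCCCCCCc1ccccc1)c1c(O)cc2c(c1O)[C@@H]1C[C@H](O2)Oc2cc(OCc3ccccc3)ccc21 | intermediate
10 | bis(O-benzyl) ether of 9 (OBn on D2 and D6), flavan numbering (2S,4R) | O=C(CCCCCCCCc1ccccc1)c1c(OCc3ccccc3)cc2c(c1OCc1ccccc1)[C@@H]1C[C@H](O2)Oc2cc(OCc3ccccc3)ccc21 | intermediate
11 | [4-(benzyloxy)phenyl]magnesium bromide | Br[Mg]c1ccc(OCc2ccccc2)cc1 | starting material
12 | [4-(benzyloxy)phenyl]zinc chloride | Cl[Zn]c1ccc(OCc2ccccc2)cc1 | intermediate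
13 | trimethylsilyl ether of 14 (OSiMe3 on D4), (2S,4R) | O=C(CCCCCCCCc1ccccc1)c1c(OCc2ccccc2)cc(O[Si](C)(C)C)c([C@@H]2C[C@@H](c3ccc(OCc4ccccc4)cc3)Oc3cc(OCc4ccccc4)ccc32)c1OCc1ccccc1 | intermediate
14 | 1-{2,6-bis(benzyloxy)-3-[(2S,4R)-7-(benzyloxy)-2-[4-(benzyloxy)phenyl]chroman-4-yl]-4-hydroxyphenyl}-9-phenylnonan-1-one | O=C(CCCCCCCCc1ccccc1)c1c(OCc2ccccc2)cc(O)c([C@@H]2C[C@@H](c3ccc(OCc4ccccc4)cc3)Oc3cc(OCc4ccccc4)ccc32)c1OCc1ccccc1 | intermediate
15 | (+)-myristinin D, 1-{2,4,6-trihydroxy-3-[(2S,4R)-7-hydroxy-2-(4-hydroxyphenyl)chroman-4-yl]phenyl}-9-phenylnonan-1-one | O=C(CCCCCCCCc1ccccc1)c1c(O)cc(O)c([C@@H]2C[C@@H](c3ccc(O)cc3)Oc3cc(O)ccc32)c1O | target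

## Step count and least certain steps

Total step count: 6. Longest linear sequence: 5 steps (1 or 5 → 15).

**Step 5 (key step).** Three things could go wrong:
- ionisation of the other acetal bond (C2–O1), which would lead to the ring system fused to the D ring;
- transfer of the aryl group from a metal held by a D-ring oxygen to the syn face, with loss of the trans selectivity;
- proton loss from C3 of the cation to an enol ether, or acid-mediated re-ionisation of C2–O1 in the product with epimerisation at C2.

Fallback, from 10 back to 15: the bridge is opened first with a sulfur nucleophile and the arylation is then run on a monocyclic donor with no tethered oxygen.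
- PhSH and BF3·OEt2 should give 1-{2,6-bis(benzyloxy)-3-[(4R)-7-(benzyloxy)-2-(phenylsulfanyl)chroman-4-yl]-4-hydroxyphenyl}-9-phenylnonan-1-one F1.
- Benzylation of the freed phenol gives the tris(benzyloxy) thioacetal F2.
- Oxidation (mCPBA, NaHCO3) gives the anomeric sulfone F3.
- Displacement of the sulfinate by 12 through the same oxocarbenium ion should give the pentabenzyl ether of the target, 1-{2,4,6-tris(benzyloxy)-3-[(2S,4R)-7-(benzyloxy)-2-[4-(benzyloxy)phenyl]chroman-4-yl]phenyl}-9-phenylnonan-1-one F4.
- Hydrogenolysis as in step 6 returns to 15.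

**Step 3.** Possible failures are slow turnover or eroded enantioselectivity (the ortho-hydroxy enal can hold the catalyst as a cyclic N,O-acetal, and the acidic nucleophile can protonate or desilylate it) and a second alkylation of 4 at D5. Closure of the bridge through the D2 oxygen in place of D4 may also occur; this is harmless, because the bridging oxygen is released again in step 5 and all D-ring oxygens end as free phenols.

Fallback, from 4 and 7 back to 9: the same cascade with an achiral amine salt (pyrrolidine, AcOH), then acid, gives 9 together with the enantiomer of 9 F5 as the racemate. Preparative chromatography on a chiral stationary phase then returns 9.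

**Step 4.** C-benzylation at the free D5 position of the phenoxide and incomplete alkylation of the chelated phenol are the likely problems.

Fallback, from 9 back to 15: the benzylation is dropped in favour of transient silylation.
- N,O-bis(trimethylsilyl)acetamide gives the bis(trimethylsilyl) ether of 9 F6, used crude.
- The conditions of step 5 should give the tris(trimethylsilyl) ether of the arylated flavan F7.
- Acidic work-up gives 1-{3-[(2S,4R)-7-(benzyloxy)-2-[4-(benzyloxy)phenyl]chroman-4-yl]-2,4,6-trihydroxyphenyl}-9-phenylnonan-1-one F8.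
- Hydrogenolysis of its two benzyl ethers returns to 15.

**Step 6.** Over-reduction is the risk: hydrogenolysis of the benzylic C2–O1 bond or reduction of the aryl ketone during removal of four benzyl groups.

Fallback, from 14 back to 15: non-reductive debenzylation with BCl3 and pentamethylbenzene as cation scavenger (CH2Cl2, −78 °C). The low temperature and the scavenger are meant to protect the acid-labile C4–D3 bond. This fallback makes no new compound (F0).

## Further compounds

F1 | step 5 | 1-{2,6-bis(benzyloxy)-3-[(4R)-7-(benzyloxy)-2-(phenylsulfanyl)chroman-4-yl]-4-hydroxyphenyl}-9-phenylnonan-1-one (both C2 epimers) | O=C(CCCCCCCCc1ccccc1)c1c(OCc2ccccc2)cc(O)c([C@@H]2CC(Sc3ccccc3)Oc3cc(OCc4ccccc4)ccc32)c1OCc1ccccc1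
F2 | step 5 | 1-{2,4,6-tris(benzyloxy)-3-[(4R)-7-(benzyloxy)-2-(phenylsulfanyl)chroman-4-yl]phenyl}-9-phenylnonan-1-one | O=C(CCCCCCCCc1ccccc1)c1c(OCc2ccccc2)cc(OCc2ccccc2)c([C@@H]2CC(Sc3ccccc3)Oc3cc(OCc4ccccc4)ccc32)c1OCc1ccccc1
F3 | step 5 | 1-{2,4,6-tris(benzyloxy)-3-[(4R)-7-(benzyloxy)-2-(phenylsulfonyl)chroman-4-yl]phenyl}-9-phenylnonan-1-one | O=C(CCCCCCCCc1ccccc1)c1c(OCc2ccccc2)cc(OCc2ccccc2)c([C@@H]2CC(S(=O)(=O)c3ccccc3)Oc3cc(OCc4ccccc4)ccc32)c1OCc1ccccc1
F4 | step 5 | 1-{2,4,6-tris(benzyloxy)-3-[(2S,4R)-7-(benzyloxy)-2-[4-(benzyloxy)phenyl]chroman-4-yl]phenyl}-9-phenylnonan-1-one | O=C(CCCCCCCCc1ccccc1)c1c(OCc2ccccc2)cc(OCc2ccccc2)c([C@@H]2C[C@@H](c3ccc(OCc4ccccc4)cc3)Oc3cc(OCc4ccccc4)ccc32)c1OCc1ccccc1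
F5 | step 3 | enantiomer of 9 (flavan numbering (2R,4S)) | O=C(CCCCCCCCc1ccccc1)c1c(O)cc2c(c1O)[C@H]1C[C@@H](O2)Oc2cc(OCc3ccccc3)ccc21
F6 | step 4 | bis(trimethylsilyl) ether of 9 (OSiMe3 on D2 and D6) | O=C(CCCCCCCCc1ccccc1)c1c(O[Si](C)(C)C)cc2c(c1O[Si](C)(C)C)[C@@H]1C[C@H](O2)Oc2cc(OCc3ccccc3)ccc21
F7 | step 4 | tris(trimethylsilyl) ether of F8 (OSiMe3 on D2, D4 and D6), (2S,4R) | O=C(CCCCCCCCc1ccccc1)c1c(O[Si](C)(C)C)cc(O[Si](C)(C)C)c([C@@H]2C[C@@H](c3ccc(OCc4ccccc4)cc3)Oc3cc(OCc4ccccc4)ccc32)c1O[Si](C)(C)C
F8 | step 4 | 1-{3-[(2S,4R)-7-(benzyloxy)-2-[4-(benzyloxy)phenyl]chroman-4-yl]-2,4,6-trihydroxyphenyl}-9-phenylnonan-1-one | O=C(CCCCCCCCc1ccccc1)c1c(O)cc(O)c([C@@H]2C[C@@H](c3ccc(OCc4ccccc4)cc3)Oc3cc(OCc4ccccc4)ccc32)c1O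
F0 | step 6 | none | none
A1 | alternative 1 | (2S)-7-(benzyloxy)-2-[4-(benzyloxy)phenyl]chroman-4-ol | OC1C[C@@H](c2ccc(OCc3ccccc3)cc2)Oc2cc(OCc3ccccc3)ccc12
A2 | alternative 2 | [4-(benzyloxy)-2-hydroxyphenyl][2,4,6-tris(benzyloxy)phenyl]methanol | OC(c1ccc(OCc2ccccc2)cc1O)c1c(OCc2ccccc2)cc(OCc2ccccc2)cc1OCc1ccccc1
A3 | alternative 2 | (2R,4R)-7-(benzyloxy)-2-[4-(benzyloxy)phenyl]-4-[2,4,6-tris(benzyloxy)phenyl]chroman (2,4-cis) | C(Oc1cc(OCc2ccccc2)c([C@@H]2C[C@H](c3ccc(OCc4ccccc4)cc3)Oc3cc(OCc4ccccc4)ccc32)c(OCc2ccccc2)c1)c1ccccc1
A4 | alternative 3 | 7-(benzyloxy)-2-[4-(benzyloxy)phenyl]chromenylium chloride | [Cl-].[o+]1c(-c2ccc(OCc3ccccc3)cc2)ccc2ccc(OCc3ccccc3)cc12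
A5 | alternative 3 | bridged ketal with the B ring on the ketal carbon (flavan numbering (2R,4R); C2 bonded to O1, O(D4) and the 4-(benzyloxy)phenyl group; 7-OBn; OH on D2 and D6) | O=C(CCCCCCCCc1ccccc1)c1c(O)cc2c(c1O)[C@@H]1C[C@](c3ccc(OCc4ccccc4)cc3)(O2)Oc2cc(OCc3ccccc3)ccc21
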